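Remark on the chemistry: target atom labels are used for all intermediates. The oxanone ring is O1, C2 (bears the side chain), C3 (bears the ester oxygen), C4, C5, C6 (lactone carbonyl); the side chain is C1′–C8′, joined through C2′; the dienoate is C1″–C8″. The sense of induction of (+)-(NMI)2ZrCl2 (S-configured 2-methylalkyl alanes from 1-alkenes) and the fast-reacting carbinol enantiomer under titanium/tartrate conditions are taken from the accepted models for these reagents.

## The problem

The target is an ester of two halves. The alcohol half is a cis-2,3-disubstituted oxan-6-one whose C2 carries a (2S,4R,6E)-4,6-dimethyloct-6-en-2-yl chain. The acid half is a (2E,4E)-4-methylocta-2,4-dienoic acid with one stereocentre, C6″, that bears two free primary alcohols.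

Four of the five stereocentres form one array, C3–C2–C2′–(C3′)–C4′, and all four substituents (O on C3, O1 on C2, C1′ methyl on C2′, methyl on C4′) are syn in the zigzag chain. C2′ can control C2 (the C2–O/C2′–Me syn relation is the Felkin–Anh relation) and C2 can control C3. C4′ (1,3 to C2′ across a CH2) and the remote C6″ need external control.

The hardest point is not a stereocentre but the identity of the two oxygens. O1 on C2 is δ to the C6 carboxyl and must be the ring oxygen, while the oxygen on C3 is γ and must carry the dienoyl group. A free 2,3-diol closes through the C3 oxygen to the five-membered lactone, and a free C3–OH on the saturated δ-lactone can translactonise. The two oxygens therefore have to be told apart by the way the ring is built.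

The trisubstituted C6′=C7′ alkene is the most electron-rich group in the molecule, so OsO4, peracids, dioxiranes and ozone are excluded once it is in place. The dienoate is base-sensitive at C6″–H and isomerisable, and the free diol can transfer acyl groups, so the ester must be completed late and the diol unmasked last.

The feature that makes the key step possible is this: C3, C4, C5 and C6 of the oxanone carry oxygen at C3 and C6 (a 1,4-relationship), with ring O1 on the neighbouring C2. These are the four carbons of a furan (furan C2–C5), and O1–C2 is the carbinol of a 2-furylcarbinol. Oxidative ring expansion of that carbinol makes the carbinol oxygen the ring oxygen and leaves C3 as a ketone, so the regiochemistry of the two oxygens cannot go wrong.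

## Retrosynthesis

**Unmasking and C2″=C3″.** The two O–Si bonds of 28 are cut last to give target 29. In 28 the C2″=C3″ bond is cut (Horner–Wadsworth–Emmons) into phosphonoacetate 20 and enal 27. The neighbouring cut, the ester C–O bond with a complete dienoic acid, would ask a hindered alcohol to take up an activated, isomerisable dienoic acid. The olefination joins the halves under weak base and needs only E selectivity at a disubstituted alkene.

**Ring alkene and ester.** 20 comes from 19 by saturating C4=C5, and 19 from alcohol 17 and acid 18 by simple acylation. The acyl group is put on while the ring is still unsaturated and flat, so a free C3–OH never sits on a saturated δ-lactone. The precursor 17 has no phosphorus and no ester. The forward reactions must reduce a conjugated cis-alkene without touching C6′=C7′.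

**Oxidation-level shift.** 17 is an isomer of lactol 15. No bond is cut: the C6 lactol hydrogen is moved to the C3 ketone. A separate oxidation and reduction would pass through the isolated, easily enolised enedione 16. The forward reaction must set C3 cis to the side chain.

**Key disconnection.** In 15 the O1–C6 hemiacetal bond is cut and C3/C6 are returned to the furan oxidation level, which gives furylcarbinol 13 (Achmatowicz transform). This removes the ring, the ketone, the lactol and the regiochemical problem at once. 13 has one heteroatom functional group and is reached from an aldehyde in one step. The forward reaction must oxidise the furan and not C6′=C7′, and should accept only the correct C2 epimer.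

**C2–C3 bond.** 13 is cut between the carbinol carbon and the furan into aldehyde 10 and furan 11. The Felkin–Anh preference of the α-methyl aldehyde gives the needed C2/C2′ syn relation. The alternative cut at C2–C2′ would require a configurationally defined secondary alkyl metal.

**Side chain.** Aldehyde 10 comes from alcohol 9. The C2′–C1′ and C4′–methyl bonds are cut in turn (carboalumination), with the C2′–C3′ bond cut between them (vinylation), through diene 7 back to diene 4. One zirconium catalyst sets both methyl-bearing centres, and the repeating unit is a propene equivalent (methyl from Me3Al, two carbons from vinyl bromide 5). Auxiliary-based alkylations would need two auxiliaries and about twice the steps.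

**Diene 4.** The C4′... C5′–C6′ bond (allyl to alkenyl) is cut into bromide 1 and allyl bromide 2. The E geometry of C6′=C7′ is bought with 1 and never has to be made.

**Acid half.** Enal 27 comes from the isobutenyl compound 25 by oxidation of its E-methyl group, and 25 from diol 24 and lactone 23. In 23 the C6″–C5″ bond is cut (conjugate addition) into butenolide 21 and boronic acid 22. The lactone ring of 23 holds both future hydroxyl arms, so one catalytic step sets C6″ and no differentiation of the two alcohols is needed.

## Roads not taken

**Alternative 1:** the most obvious plan. Cut the ester C–O bond and open the lactone to a 2,3-diol made by asymmetric dihydroxylation (K2OsO2(OH)4, (DHQD)2PHAL) of the (E)-alkenoate A1. The hydroxy-lactone is then esterified with the protected dienoic acid A3 under Yamaguchi conditions. Three structural reasons speak against it.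
- The osmium reagent would attack the trisubstituted C6′=C7′ alkene before the 1,2-disubstituted one.
- The diol closes through the C3 oxygen to the γ-lactone A2, so the wrong oxygen is in the ring and must be corrected by protection, opening and relactonisation.
- Activating a 2,4-dienoic acid towards a hindered alcohol risks E/Z isomerisation.

The chosen plan fixes the oxygen roles by construction and uses no oxidant that sees an isolated alkene.

**Alternative 2:** form the C3–O ester bond and the C3 centre together. Zerovalent palladium would open the trans-γ,δ-epoxy enoate A4 with the carboxylic acid with net retention (double inversion through the π-allyl complex), followed by alkene reduction and lactonisation. It is attractive because O1 and the C3 oxygen are differentiated in the union. It fails on three counts.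
- The epoxide oxygen must come from an electrophilic oxidant, which prefers C6′=C7′.
- The product is itself an allylic ester that can re-ionise, so C3 can erode.
- The C4=C5 alkene would have to be reduced in the presence of the dienoate.

**Alternative 3:** cut C2–C3 and set both centres in one union, by a vinylogous Mukaiyama aldol of 2-(trimethylsilyloxy)furan with aldehyde 10 to give butenolide A5. The step is short and convergent, but it puts the C3 oxygen into a five-membered lactone and leaves the C2 hydroxyl free, the reverse of the target. Turning A5 into the δ-lactone with an acyl group on C3 runs against the thermodynamic preference and would cost four or five operations. The Achmatowicz route uses the same furan carbons but delivers the six-membered ring directly.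

Key step: step 6

## Route

Step 1
Reactants: 1 (E)-2-bromobut-2-ene; 2 3-bromoprop-1-ene (allyl bromide)
Product: 4 (E)-4-methylhexa-1,4-diene, via (Z)-but-2-en-2-yllithium 3 (not isolated)
Conditions: t-BuLi (2 equiv), Et2O, −78 °C; then 2, −78 to 0 °C; distillation
Reagents that add atoms: none
Why: Bromine–lithium exchange on an alkenyl bromide retains the double-bond geometry, and alkylation of the alkenyllithium by allyl bromide (SN2 and SN2′ give the same product) should carry the E geometry of 1 into the future C6′=C7′ alkene.

Step 2
Reactants: 4 (E)-4-methylhexa-1,4-diene; 5 bromoethene (vinyl bromide)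
Product: 7 (4R,6E)-4,6-dimethylocta-1,6-diene, via alkyldimethylalane 6 (not isolated)
Conditions: Me3Al, (+)-bis(1-neomenthylindenyl)zirconium dichloride [(+)-(NMI)2ZrCl2] (cat.), methylaluminoxane (cat.), CH2Cl2, 0 °C to rt; volatiles removed; Zn(OTf)2, DMF, 70 °C; then 5, Pd(DPEphos)Cl2 (cat.), i-Bu2AlH (cat.), rt
Reagents that add atoms: trimethylaluminium C[Al](C)C
Why: Zirconium-catalysed asymmetric carboalumination (ZACA) adds Me–Al only to the monosubstituted alkene, the chiral zirconocene choosing the face that sets C4′ in alane 6; transmetalation to zinc and Negishi coupling with vinyl bromide should then give the next terminal alkene without touching the new centre.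

Step 3
Reactants: 7 (4R,6E)-4,6-dimethylocta-1,6-diene
Product: 9 (2S,4R,6E)-2,4,6-trimethyloct-6-en-1-ol, via alkyldimethylalane 8 (not isolated)
Conditions: Me3Al, (+)-(NMI)2ZrCl2 (cat.), methylaluminoxane (cat.), CH2Cl2, 0 °C to rt; then dry O2, −20 °C to rt; aqueous NaOH work-up; chromatography
Reagents that add atoms: trimethylaluminium C[Al](C)C; dioxygen O=O
Why: A second ZACA cycle with the same catalyst enantiomer should set C2′ syn to C4′ by reagent control, and oxidation of the C–Al bond gives the primary alcohol; stereoisomers from incomplete face selectivity in either cycle are diastereomers at this stage and should be separable.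

Step 4
Reactants: 9 (2S,4R,6E)-2,4,6-trimethyloct-6-en-1-ol
Product: 10 (2S,4R,6E)-2,4,6-trimethyloct-6-enal
Conditions: TEMPO (cat.), PhI(OAc)2, CH2Cl2, rt; used directly
Reagents that add atoms: none
Why: Oxoammonium-mediated oxidation of a primary alcohol stops at the aldehyde under non-basic conditions, which should leave the α-stereocentre C2′ and the trisubstituted alkene untouched.

Step 5
Reactants: 10 (2S,4R,6E)-2,4,6-trimethyloct-6-enal; 11 furan
Product: 13 (1R,2S,4R,6E)-1-(furan-2-yl)-2,4,6-trimethyloct-6-en-1-ol, via furan-2-yllithium 12 (not isolated)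
Conditions: 11, n-BuLi, THF, −78 to 0 °C; then 10, −78 °C; H2O
Reagents that add atoms: none
Why: Addition of an aryllithium to an α-methyl aldehyde follows the Felkin–Anh model, which should favour the carbinol (future C2) syn to the C1′ methyl group; the minor C2 epimer is carried along because step 6 consumes only the 1R carbinol.

Step 6
Reactants: 13 (1R,2S,4R,6E)-1-(furan-2-yl)-2,4,6-trimethyloct-6-en-1-ol
Product: 15 (2R)-2-[(2S,4R,6E)-4,6-dimethyloct-6-en-2-yl]-6-hydroxy-2H-pyran-3(6H)-one (mixture at the lactol carbon), via open-chain Z-keto-enal 14 (not isolated)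
Conditions: Ti(OiPr)4 (20 mol%), D-(−)-diisopropyl tartrate (24 mol%), t-BuOOH (substoichiometric, matched to the content of the 1R epimer), 4 Å molecular sieves, CH2Cl2, −20 °C
Reagents that add atoms: tert-butyl hydroperoxide CC(C)(C)OO
Why: This is an Achmatowicz rearrangement run under Sharpless kinetic-resolution conditions: the carbinol binds to the titanium tartrate, the bound peroxide oxidises the adjacent furan double bond, and the oxidised furan opens to the Z-keto-enal 14. The carbinol oxygen then adds to the aldehyde (6-exo-trig hemiacetal closure), so the oxygen set on C2 becomes ring O1, furan C2 becomes the C3 ketone and furan C5 the C6 lactol. The closest known reaction type is the titanium tartrate/t-BuOOH oxidation of secondary 2-furylcarbinols, which is a ring expansion and a kinetic resolution at once. No stereocentre of the target is created; the lactol centre at C6 is uncontrolled and is removed in step 7. The first selectivity needed is between the two C2 epimers: with the furan double bond taken as the alkene of the allylic-alcohol mnemonic, D-(−)-tartrate should make the R carbinol the fast-reacting one, so the minor epimer from step 5 stays behind as unchanged carbinol and is separated. The second is chemoselectivity for the furan over C6′=C7′, which is secured because titanium delivers the peroxide only to a double bond next to the bound hydroxyl and does not epoxidise an isolated alkene. The deficit of peroxide keeps the slow epimer from reacting.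

Step 7
Reactants: 15 (2R)-2-[(2S,4R,6E)-4,6-dimethyloct-6-en-2-yl]-6-hydroxy-2H-pyran-3(6H)-one
Product: 17 (5R,6R)-6-[(2S,4R,6E)-4,6-dimethyloct-6-en-2-yl]-5-hydroxy-5,6-dihydro-2H-pyran-2-one, via pyran-2,5-dione 16 (not isolated)
Conditions: RuCl[(S,S)-TsDPEN](p-cymene) (2–5 mol%), Et3N (10 mol%), CH2Cl2, rt
Reagents that add atoms: none
Why: Internal redox isomerisation of an Achmatowicz lactol by a transfer-hydrogenation catalyst: the ruthenium amide dehydrogenates the lactol to enedione 16 and the ruthenium hydride returns the hydrogen to the C3 ketone; the (S,S) catalyst places the alkene carbon C4 on the arene side and attacks the face anti to the branched C2 substituent, so catalyst preference and steric approach should both give the 3R carbinol cis to the side chain.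

Step 8
Reactants: 17 (5R,6R)-6-[(2S,4R,6E)-4,6-dimethyloct-6-en-2-yl]-5-hydroxy-5,6-dihydro-2H-pyran-2-one; 18 2-(diethoxyphosphoryl)acetic acid
Product: 19 (2R,3R)-2-[(2S,4R,6E)-4,6-dimethyloct-6-en-2-yl]-6-oxo-3,6-dihydro-2H-pyran-3-yl 2-(diethoxyphosphoryl)acetate
Conditions: N,N′-diisopropylcarbodiimide, DMAP (cat.), CH2Cl2, 0 °C to rt
Reagents that add atoms: none
Why: Steglich esterification of a secondary alcohol with a small acid proceeds with retention at C3; acylating while the ring is still unsaturated means a free C3–OH never sits on a saturated δ-lactone, where it could translactonise to the γ-lactone.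

Step 9
Reactants: 19 (2R,3R)-2-[(2S,4R,6E)-4,6-dimethyloct-6-en-2-yl]-6-oxo-3,6-dihydro-2H-pyran-3-yl 2-(diethoxyphosphoryl)acetate
Product: 20 (2R,3R)-2-[(2S,4R,6E)-4,6-dimethyloct-6-en-2-yl]-6-oxooxan-3-yl 2-(diethoxyphosphoryl)acetate
Conditions: H2 (1 atm), RhCl(PPh3)3 (cat.), benzene/EtOH, rt
Reagents that add atoms: none
Why: Homogeneous hydrogenation with RhCl(PPh3)3 reduces cis-disubstituted alkenes but not trisubstituted ones, so C4=C5 should be saturated while C6′=C7′ survives, and unlike Pd on carbon the catalyst does not ionise the allylic ester.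

Step 10
Reactants: 21 furan-2(5H)-one; 22 (2-methylprop-1-en-1-yl)boronic acid
Product: 23 (4R)-4-(2-methylprop-1-en-1-yl)oxolan-2-one
Conditions: [Rh(OH)((R)-BINAP)]2 (cat.), dioxane/H2O 10:1, 40 °C
Reagents that add atoms: none
Why: Rhodium-catalysed asymmetric 1,4-addition of an alkenylboronic acid (Hayashi–Miyaura reaction) sets C6″; the (R)-BINAP complex should add to the face that gives the 4R lactone, the same facial sense by which the (S)-ligand gives (S)-3-substituted cyclohexanones, and water protonates the rhodium enolate.

Step 11
Reactants: 23 (4R)-4-(2-methylprop-1-en-1-yl)oxolan-2-one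
Product: 24 (2R)-2-(2-methylprop-1-en-1-yl)butane-1,4-diol
Conditions: LiAlH4, THF, 0 °C to rt
Reagents that add atoms: none
Why: Hydride reduction of the lactone opens it to the 1,4-diol, which gives both hydroxyl arms of the acid half in one operation without touching the stereocentre or the alkene.

Step 12
Reactants: 24 (2R)-2-(2-methylprop-1-en-1-yl)butane-1,4-diol
Product: 25 (2R)-1,4-bis[(tert-butyldimethylsilyl)oxy]-2-(2-methylprop-1-en-1-yl)butane
Conditions: TBSCl, imidazole, DMF, rt
Reagents that add atoms: tert-butyldimethylsilyl chloride CC(C)(C)[Si](C)(C)Cl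
Why: Both primary alcohols are silylated; silyl ethers are chosen because they survive selenium dioxide, the olefination and can be removed at the end by fluoride without base.

Step 13
Reactants: 25 (2R)-1,4-bis[(tert-butyldimethylsilyl)oxy]-2-(2-methylprop-1-en-1-yl)butane
Product: 27 (2E,4R)-6-[(tert-butyldimethylsilyl)oxy]-4-{[(tert-butyldimethylsilyl)oxy]methyl}-2-methylhex-2-enal, via E-allylic alcohol 26 (not isolated)
Conditions: SeO2 (cat.), t-BuOOH, CH2Cl2, rt; crude mixture then MnO2, CH2Cl2, rt
Reagents that add atoms: tert-butyl hydroperoxide CC(C)(C)OO (oxygen relayed by SeO2)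
Why: Selenium dioxide allylic oxidation (ene reaction, then [2,3]-sigmatropic shift) acts at the more substituted end of a trisubstituted alkene and on the E-methyl group, so it should give the E-allylic alcohol 26 and some enal while sparing the C6″ methine; MnO2 converges the mixture to enal 27.

Step 14
Reactants: 20 (2R,3R)-2-[(2S,4R,6E)-4,6-dimethyloct-6-en-2-yl]-6-oxooxan-3-yl 2-(diethoxyphosphoryl)acetate; 27 (2E,4R)-6-[(tert-butyldimethylsilyl)oxy]-4-{[(tert-butyldimethylsilyl)oxy]methyl}-2-methylhex-2-enal
Product: 28 (2R,3R)-2-[(2S,4R,6E)-4,6-dimethyloct-6-en-2-yl]-6-oxooxan-3-yl (2E,4E,6R)-8-[(tert-butyldimethylsilyl)oxy]-6-{[(tert-butyldimethylsilyl)oxy]methyl}-4-methylocta-2,4-dienoate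
Conditions: LiCl, i-Pr2NEt, MeCN, rt
Reagents that add atoms: none
Why: Horner–Wadsworth–Emmons olefination under Masamune–Roush conditions is E-selective with enals, and the weak amine base should neither epimerise C6″ through the dienolate nor open the lactone.

Step 15
Reactants: 28 (2R,3R)-2-[(2S,4R,6E)-4,6-dimethyloct-6-en-2-yl]-6-oxooxan-3-yl (2E,4E,6R)-8-[(tert-butyldimethylsilyl)oxy]-6-{[(tert-butyldimethylsilyl)oxy]methyl}-4-methylocta-2,4-dienoate
Product: 29 (2R,3R)-2-[(2S,4R,6E)-4,6-dimethyloct-6-en-2-yl]-6-oxooxan-3-yl (2E,4E,6R)-8-hydroxy-6-(hydroxymethyl)-4-methylocta-2,4-dienoate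
Conditions: HF·pyridine, pyridine, THF, 0 °C to rt
Reagents that add atoms: none
Why: Buffered hydrogen fluoride cleaves primary silyl ethers under weakly acidic conditions, where the liberated hydroxyls should not attack the ester or lactone and the dienoate should not isomerise.

## Compound list

1 | (E)-2-bromobut-2-ene | C/C=C(\C)Br | starting material
2 | 3-bromoprop-1-ene (allyl bromide) | C=CCBr | starting material
3 | (Z)-but-2-en-2-yllithium | C/C=C(\C)[Li] | intermediate
4 | (E)-4-methylhexa-1,4-diene | C/C=C(\C)CC=C | intermediate
5 | bromoethene (vinyl bromide) | C=CBr | starting material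
6 | dimethyl[(2S,4E)-2,4-dimethylhex-4-en-1-yl]alumane | C/C=C(\C)C[C@H](C)C[Al](C)C | intermediate
7 | (4R,6E)-4,6-dimethylocta-1,6-diene | C/C=C(\C)C[C@H](C)CC=C | intermediate
8 | dimethyl[(2S,4R,6E)-2,4,6-trimethyloct-6-en-1-yl]alumane | C/C=C(\C)C[C@H](C)C[C@H](C)C[Al](C)C | intermediate
9 | (2S,4R,6E)-2,4,6-trimethyloct-6-en-1-ol | C/C=C(\C)C[C@H](C)C[C@H](C)CO | intermediate
10 | (2S,4R,6E)-2,4,6-trimethyloct-6-enal | C/C=C(\C)C[C@H](C)C[C@H](C)C=O | intermediate
11 | furan | c1ccoc1 | starting material
12 | furan-2-yllithium | [Li]c1ccco1 | intermediate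
13 | (1R,2S,4R,6E)-1-(furan-2-yl)-2,4,6-trimethyloct-6-en-1-ol | C/C=C(\C)C[C@H](C)C[C@H](C)[C@@H](O)c1ccco1 | intermediate
14 | (2Z,5R,6S,8R,10E)-5-hydroxy-6,8,10-trimethyl-4-oxododeca-2,10-dienal | C/C=C(\C)C[C@H](C)C[C@H](C)[C@@H](O)C(=O)/C=C\C=O | intermediate
15 | (2R)-2-[(2S,4R,6E)-4,6-dimethyloct-6-en-2-yl]-6-hydroxy-2H-pyran-3(6H)-one | C/C=C(\C)C[C@H](C)C[C@H](C)[C@H]1OC(O)C=CC1=O | intermediate
16 | (6R)-6-[(2S,4R,6E)-4,6-dimethyloct-6-en-2-yl]-2H-pyran-2,5(6H)-dione | C/C=C(\C)C[C@H](C)C[C@H](C)[C@H]1OC(=O)C=CC1=O | intermediate
17 | (5R,6R)-6-[(2S,4R,6E)-4,6-dimethyloct-6-en-2-yl]-5-hydroxy-5,6-dihydro-2H-pyran-2-one | C/C=C(\C)C[C@H](C)C[C@H](C)[C@H]1OC(=O)C=C[C@H]1O | intermediate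
18 | 2-(diethoxyphosphoryl)acetic acid | CCOP(=O)(CC(=O)O)OCC | starting material
19 | (2R,3R)-2-[(2S,4R,6E)-4,6-dimethyloct-6-en-2-yl]-6-oxo-3,6-dihydro-2H-pyran-3-yl 2-(diethoxyphosphoryl)acetate | C/C=C(\C)C[C@H](C)C[C@H](C)[C@H]1OC(=O)C=C[C@H]1OC(=O)CP(=O)(OCC)OCC | intermediate
20 | (2R,3R)-2-[(2S,4R,6E)-4,6-dimethyloct-6-en-2-yl]-6-oxooxan-3-yl 2-(diethoxyphosphoryl)acetate | C/C=C(\C)C[C@H](C)C[C@H](C)[C@H]1OC(=O)CC[C@H]1OC(=O)CP(=O)(OCC)OCC | intermediate
21 | furan-2(5H)-one | O=C1C=CCO1 | starting material
22 | (2-methylprop-1-en-1-yl)boronic acid | CC(C)=CB(O)O | starting material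
23 | (4R)-4-(2-methylprop-1-en-1-yl)oxolan-2-one | O=C1C[C@H](C=C(C)C)CO1 | intermediate
24 | (2R)-2-(2-methylprop-1-en-1-yl)butane-1,4-diol | CC(C)=C[C@H](CO)CCO | intermediate
25 | (2R)-1,4-bis[(tert-butyldimethylsilyl)oxy]-2-(2-methylprop-1-en-1-yl)butane | CC(C)=C[C@H](CO[Si](C)(C)C(C)(C)C)CCO[Si](C)(C)C(C)(C)C | intermediate
26 | (2E,4R)-6-[(tert-butyldimethylsilyl)oxy]-4-{[(tert-butyldimethylsilyl)oxy]methyl}-2-methylhex-2-en-1-ol | OC/C(C)=C/[C@H](CO[Si](C)(C)C(C)(C)C)CCO[Si](C)(C)C(C)(C)C | intermediate
27 | (2E,4R)-6-[(tert-butyldimethylsilyl)oxy]-4-{[(tert-butyldimethylsilyl)oxy]methyl}-2-methylhex-2-enal | O=C/C(C)=C/[C@H](CO[Si](C)(C)C(C)(C)C)CCO[Si](C)(C)C(C)(C)C | intermediate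
28 | (2R,3R)-2-[(2S,4R,6E)-4,6-dimethyloct-6-en-2-yl]-6-oxooxan-3-yl (2E,4E,6R)-8-[(tert-butyldimethylsilyl)oxy]-6-{[(tert-butyldimethylsilyl)oxy]methyl}-4-methylocta-2,4-dienoate | C/C=C(\C)C[C@H](C)C[C@H](C)[C@H]1OC(=O)CC[C@H]1OC(=O)/C=C/C(C)=C/[C@H](CO[Si](C)(C)C(C)(C)C)CCO[Si](C)(C)C(C)(C)C | intermediate
29 | (2R,3R)-2-[(2S,4R,6E)-4,6-dimethyloct-6-en-2-yl]-6-oxooxan-3-yl (2E,4E,6R)-8-hydroxy-6-(hydroxymethyl)-4-methylocta-2,4-dienoate | C/C=C(\C)C[C@H](C)C[C@H](C)[C@H]1OC(=O)CC[C@H]1OC(=O)/C=C/C(C)=C/[C@H](CO)CCO | target

## Step count and least certain steps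

Total: 15 steps. Longest linear sequence: 11 steps (steps 1–9, 14, 15); the acid half takes 4 steps (10–13) before the union.

**Step 6 (key step).** The likeliest failure is insufficient rate discrimination between the two C2 epimers of 13, because the branched C2′ centre next to the carbinol also interacts with the tartrate complex, or slow turnover of this hindered carbinol. The fallback gives up the furan and builds the ring by metathesis. It sets out from aldehyde 10. Syn-selective alkoxyallylboration with the (Z)-γ-(4-methoxybenzyloxy)allyl diisopinocampheylborane made from (−)-Ipc2BOMe should give (3R,4R,5S,7R,9E)-3-[(4-methoxyphenyl)methoxy]-5,7,9-trimethylundeca-1,9-dien-4-ol F1, in which the two oxygens are differentiated by reagent control. Acryloyl chloride and i-Pr2NEt give (3R,4R,5S,7R,9E)-3-[(4-methoxyphenyl)methoxy]-5,7,9-trimethylundeca-1,9-dien-4-yl prop-2-enoate F2. Ring-closing metathesis with the second-generation Grubbs catalyst gives (5R,6R)-6-[(2S,4R,6E)-4,6-dimethyloct-6-en-2-yl]-5-[(4-methoxyphenyl)methoxy]-5,6-dihydro-2H-pyran-2-one F3, and DDQ removes the benzyl-type ether. The fallback comes back to the route at alcohol 17.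

**Step 7.** Two processes may interfere: conjugate reduction of the doubly activated alkene of the transient enedione by the metal hydride, and hydride delivery to the wrong face of the C3 ketone. Enolisation at C2 under the amine is a further risk.

**Step 2 (and its repeat in step 3).** Incomplete enantioface selectivity of the carboalumination is the main risk, possibly lowered further by coordination of the nearby trisubstituted alkene to zirconium; it would give stereoisomer mixtures that are hard to purify as hydrocarbons. The fallback takes both methyl-bearing centres from a meso compound. It sets out from bromide 1 and returns at alcohol 9. meso-2,4-Dimethylpentane-1,5-diol F4 is desymmetrised by lipase-catalysed mono-acetylation with vinyl acetate to (2S,4R)-5-hydroxy-2,4-dimethylpentyl acetate F5. I2, PPh3 and imidazole give (2S,4R)-5-iodo-2,4-dimethylpentyl acetate F6. Zinc insertion and Negishi coupling with 1 (Pd(OAc)2, SPhos) give (2S,4R,6E)-2,4,6-trimethyloct-6-en-1-yl acetate F7, and K2CO3 in methanol releases 9.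

**Step 5.** Facial selectivity of the furyllithium addition may be poor, since an α-methyl group alone gives only a modest Felkin–Anh bias; this would waste material in step 6. The fallback makes C2 under reagent control. It sets out from the epimer mixture of 13: MnO2 oxidation gives (2S,4R,6E)-1-(furan-2-yl)-2,4,6-trimethyloct-6-en-1-one F8, and asymmetric transfer hydrogenation with RuCl[(R,R)-TsDPEN](p-cymene) in HCO2H/Et3N should return the single 1R epimer. It comes back to the route at 13.

**Step 9.** Hydrogenation of the conjugated ring alkene may be slow next to the bulky ester, and long reaction times could start to reduce or isomerise C6′=C7′. The fallback removes the ring alkene before the carbinol is made. It sets out from lactol 15: Zn in acetic acid reduces the enone alkene to (2R)-2-[(2S,4R,6E)-4,6-dimethyloct-6-en-2-yl]-6-hydroxyoxan-3-one F9. RuCl(TsDPEN)(p-cymene), used as whichever enantiomer delivers the cis carbinol, should isomerise this to (5R,6R)-6-[(2S,4R,6E)-4,6-dimethyloct-6-en-2-yl]-5-hydroxyoxan-2-one F10, which is acylated at once with 18 and N,N′-diisopropylcarbodiimide to limit translactonisation. It comes back to the route at phosphonate 20.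

**Step 13.** Over-oxidation or incomplete conversion in the selenium dioxide step may lower the material throughput, since the alkene is flanked by a branched centre. The fallback replaces C–H oxidation by olefin metathesis. It sets out from 25, which undergoes cross-metathesis with methacrolein (second-generation Hoveyda–Grubbs catalyst, isobutene lost) to give the E-enal directly, and comes back at 27. It makes no new compound.

## Further compounds

F1 | step 6 | (3R,4R,5S,7R,9E)-3-[(4-methoxyphenyl)methoxy]-5,7,9-trimethylundeca-1,9-dien-4-ol | C/C=C(\C)C[C@H](C)C[C@H](C)[C@@H](O)[C@H](OCc1ccc(OC)cc1)C=C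
F2 | step 6 | (3R,4R,5S,7R,9E)-3-[(4-methoxyphenyl)methoxy]-5,7,9-trimethylundeca-1,9-dien-4-yl prop-2-enoate | C/C=C(\C)C[C@H](C)C[C@H](C)[C@@H](OC(=O)C=C)[C@H](OCc1ccc(OC)cc1)C=C
F3 | step 6 | (5R,6R)-6-[(2S,4R,6E)-4,6-dimethyloct-6-en-2-yl]-5-[(4-methoxyphenyl)methoxy]-5,6-dihydro-2H-pyran-2-one | C/C=C(\C)C[C@H](C)C[C@H](C)[C@H]1OC(=O)C=C[C@H]1OCc1ccc(OC)cc1
F4 | step 2 | meso-2,4-dimethylpentane-1,5-diol | OC[C@H](C)C[C@H](C)CO
F5 | step 2 | (2S,4R)-5-hydroxy-2,4-dimethylpentyl acetate | OC[C@H](C)C[C@H](C)COC(C)=O
F6 | step 2 | (2S,4R)-5-iodo-2,4-dimethylpentyl acetate | IC[C@H](C)C[C@H](C)COC(C)=O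
F7 | step 2 | (2S,4R,6E)-2,4,6-trimethyloct-6-en-1-yl acetate | C/C=C(\C)C[C@H](C)C[C@H](C)COC(C)=O
F8 | step 5 | (2S,4R,6E)-1-(furan-2-yl)-2,4,6-trimethyloct-6-en-1-one | C/C=C(\C)C[C@H](C)C[C@H](C)C(=O)c1ccco1
F9 | step 9 | (2R)-2-[(2S,4R,6E)-4,6-dimethyloct-6-en-2-yl]-6-hydroxyoxan-3-one | C/C=C(\C)C[C@H](C)C[C@H](C)[C@H]1OC(O)CCC1=O
F10 | step 9 | (5R,6R)-6-[(2S,4R,6E)-4,6-dimethyloct-6-en-2-yl]-5-hydroxyoxan-2-one | C/C=C(\C)C[C@H](C)C[C@H](C)[C@H]1OC(=O)CC[C@H]1O
F0 | step 13 | none | none
A1 | alternative 1 | ethyl (4E,6S,8R,10E)-6,8,10-trimethyldodeca-4,10-dienoate | C/C=C(\C)C[C@H](C)C[C@H](C)/C=C/CCC(=O)OCC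
A2 | alternative 1 | (5R)-5-[(1R,2S,4R,6E)-1-hydroxy-2,4,6-trimethyloct-6-en-1-yl]oxolan-2-one | C/C=C(\C)C[C@H](C)C[C@H](C)[C@@H](O)[C@H]1CCC(=O)O1
A3 | alternative 1 | (2E,4E,6R)-8-[(tert-butyldimethylsilyl)oxy]-6-{[(tert-butyldimethylsilyl)oxy]methyl}-4-methylocta-2,4-dienoic acid | OC(=O)/C=C/C(C)=C/[C@H](CO[Si](C)(C)C(C)(C)C)CCO[Si](C)(C)C(C)(C)C
A4 | alternative 2 | methyl (2E,4R,5R,6S,8R,10E)-4,5-epoxy-6,8,10-trimethyldodeca-2,10-dienoate | C/C=C(\C)C[C@H](C)C[C@H](C)[C@H]1O[C@@H]1/C=C/C(=O)OC
A5 | alternative 3 | (5R)-5-[(1R,2S,4R,6E)-1-hydroxy-2,4,6-trimethyloct-6-en-1-yl]furan-2(5H)-one | C/C=C(\C)C[C@H](C)C[C@H](C)[C@@H](O)[C@H]1C=CC(=O)O1
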